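We decide to compare two times for each flask: how long its starting rate needs to reach the plateau, and how long the flask runs.

all flasks: L 45 mM

|  | G | Z | temperature | remark | time |
|---|---|---|---|---|---|
| cedar | 45 mM | 0.11 mM | 0 °C | run made earlier |  |
| elm | 45 mM | 0.44 mM | 35 °C | run made earlier |  |
| eta | 45.0 mM | 0.22 mM | 35 °C |  | 30 h |
| alpha | 45.0 mM | 0.22 mM | 5 °C |  | 30 h |
| beta | 45.0 mM | 0.22 mM |  | at 5 °C until 6.0 h, from then on at 65 °C | 30 h |
| epsilon | 45.0 mM | 0.22 mM | 65 °C |  | 30 h |

| run | time / h | Q / % | L / % |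
|---|---|---|---|
| cedar | 15.0 | 1.1 | 98.4 |
| cedar | 30.0 | 2.6 | 97.3 |
| cedar | 72.0 | 7.0 | 93.0 |
| cedar | 192 | 18.5 | 81.5 |
| elm | 4.00 | 72.5 | 26.5 |
| elm | 10.0 | 86.9 | 13.1 |
| elm | 20.0 | 87.2 | 13.1 |
| elm | 30.0 | 87.0 | 12.2 |

(each reading ± 0.3 percentage points)

- the numbers in the tables scatter by 0.3 percentage points (one standard deviation)
- on the list of suspects stand: 2 G -> D; L + Z <-> J; X -> Z + E; J <-> Z + Q; G + Z <-> X

- which flask leads in amount of Q, in percent of the L charged ("all alike" within 1.5 percentage points) (eta / alpha / beta / epsilon / all alike)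
- how much Q is there at the end, in percent of the L charged: eta
- how much Q is there at the end, in percent of the L charged: alpha
- how much Q is there at the end, in percent of the L charged: beta
- how much Q is there at the end, in percent of the L charged: epsilon

The cedar run climbs nearly straight: from 72.0 h to 192 h, Q gains 11 percentage points, a turnover of 0.392 h⁻¹ per Z. The elm run averages 18.5 h⁻¹ over its first 4.00 h, then reads 87.2% at 20.0 h, which we take as the plateau. As a rough step of our own, we let the logarithm of turnover run straight in temperature.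

For alpha, that step raises cedar's turnover by a factor of 1.73, so with its Z the starting rate is 0.150 mM h⁻¹. The plateau amount of Q divided by this rate is the crossing time, 262 h: a straight-line estimate of a time, which borrows the plateau of elm at 35 °C and marks no switch in the flask. Alpha stops well before its crossing, at 30 h. The slowing we can read is the closing distance to the plateau; a rate falling in step with that distance ends at 0.886 of its start, which costs about 0.57 points over the run. The straight line alone reaches 9.97%, so with that cost taken off we commit to roughly 9.40% for alpha, less than the forecast.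

Eta, with half of elm's Z at the same temperature, starts at 4.08 mM h⁻¹ and crosses at 9.62 h, earlier than its end, so it should stand on the plateau. At 65 °C our step gives a crossing of 0.353 h, shorter than the time beta spends hot, so beta and epsilon should both end on a plateau whose height no run shows.

The forecast names eta as the leader, with eta at 87% (85.5% to 88.5%), alpha at 10.3% (8.5% to 13%), and beta and epsilon each at 80% (60% to 93%). Its ground for eta: “Elm's sharp flat plateau at 87% is best read as the L/Q equilibrium”.

The flasks give 87.0% for eta, the leader, 12.0% for alpha, and 76.5% for beta and 76.5% for epsilon.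

    2 G → D (k = 76.7 L mol⁻¹ h⁻¹, Ea = 43.0 kJ mol⁻¹)
    L + Z ⇌ J (K = 177 L mol⁻¹, k = 3110 L mol⁻¹ h⁻¹, Ea = 49.0 kJ mol⁻¹, ΔH = 29.0 kJ mol⁻¹)
    X → Z + E (k = 591 h⁻¹, Ea = 77.0 kJ mol⁻¹)
    J ⇌ Z + Q (K = 0.0387 M, k = 47.7 h⁻¹, Ea = 86.0 kJ mol⁻¹, ΔH = −50.0 kJ mol⁻¹)
    G + Z ⇌ X (K = 9.38 L mol⁻¹, k = 1650 L mol⁻¹ h⁻¹, Ea = 44.0 kJ mol⁻¹, ΔH = −49.0 kJ mol⁻¹)
    (constants at 35 °C)

Alpha, left past its crossing of 262 h, holds 82.3% of Q at 300 h. The neighbour is alpha run at 20 °C. There our step gives a starting rate of 0.781 mM h⁻¹ and a crossing of 50.2 h, later than its end, with a straight line reaching 52.1%. That flask holds 31.8% of L and gives 68.0% of Q.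

The numbers in the tables stem from a simulated flask with made-up constants; noise was put on by code.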